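**Assumption:** the target has no stereocentre (C2 of the pyran carries two methyls), so there is no enantiomer to control and the route only has to deliver the correct constitution.

## Retrosynthetic overview
- Target ⇒ the 2'-O-(1,1-dimethylpropargyl) ether of 7,4'-bis-TBS-2'-hydroxygenistein, via a propargyl-Claisen / [1,5]-H / 6π-oxa-electrocyclisation cascade. This dearomatises the B-ring transiently and builds the angular 2,2-dimethylpyran onto C3' in one operation.
- That ether ⇒ 2'-hydroxygenistein with its two unhindered phenols (7-OH and 4'-OH) masked as TBS. The hindered 2'-OH is left free and the 5-OH is chelated, so propargylation is selective for 2'-OH.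
- 2'-Hydroxygenistein ⇒ phloroglucinol + 2,4-dihydroxyphenylacetic acid: a desymmetrising Friedel–Crafts acylation, then a Vilsmeier-type closure of the chromone ring.
- Ring order: A-ring acylation, then the chromone ring, then the pyran ring last.

## Route

**Step 1**
Reactants: 1 phloroglucinol; 2 2,4-dihydroxyphenylacetic acid
Product: 3 2-(2,4-dihydroxyphenyl)-1-(2,4,6-trihydroxyphenyl)ethanone
Conditions: BF3·OEt2 (solvent/reagent), 85 °C, 1.5 h
Reagents that add atoms: none
Why: BF3-promoted Friedel–Crafts (Hoesch-type) C-acylation breaks the three-fold symmetry of phloroglucinol. Mono-acylation is self-limiting because the product's ketone is chelated and deactivated, and any coumaranone formed in situ from 2 acts as an equivalent acylating agent. No stereocentre is formed.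

**Step 2**
Reactants: 3 deoxybenzoin; 4 DMF
Product: 5 2'-hydroxygenistein (5,7,2',4'-tetrahydroxyisoflavone)
Conditions: BF3·OEt2, DMF, 50 °C; then MeSO2Cl, 80 °C, 2 h
Reagents that add atoms: DMF, CN(C)C=O (supplies C2 of the chromone)
Why: Wähälä–Hase Vilsmeier-type formylation/cyclisation of a free polyhydroxy deoxybenzoin. The BF3-chelated ketone is formylated at the α-CH2, and the 2-hydroxyl then closes the pyrone ring; no stereocentre is formed.

**Step 3**
Reactants: 5 2'-hydroxygenistein; 6 TBSCl
Product: 7 7,4'-bis(O-TBS)-2'-hydroxygenistein (5,2'-dihydroxy-7,4'-bis(tert-butyldimethylsilyloxy)isoflavone)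
Conditions: TBSCl (2.1 equiv), imidazole (4 equiv), DMF, 0 °C → rt, 3 h
Reagents that add atoms: TBSCl, CC(C)(C)[Si](C)(C)Cl
Why: Bulky silylation discriminates by sterics and acidity. The acidic 7-OH and the unhindered 4'-OH react, the hindered ortho-biaryl 2'-OH is slow, and the 5-OH is H-bonded to C4=O. This leaves exactly the one phenol needed for the next step; no stereocentre is formed.

**Step 4**
Reactants: 7 bis-TBS isoflavone; 8 3-chloro-3-methylbut-1-yne
Product: 9 2'-O-(2-methylbut-3-yn-2-yl) ether
Conditions: 8 (3 equiv), K2CO3, KI, CuI (10 mol%), DMF, 50 °C, 12 h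
Reagents that add atoms: 3-chloro-3-methylbut-1-yne, CC(C)(Cl)C#C
Why: Cu(I)-catalysed O-propargylation (via a copper acetylide/allenylidene) of the hindered phenol with a tertiary propargylic chloride. The chelated 5-OH does not react; no stereocentre is formed.

**Step 5**
Reactant: 9 propargyl ether
Product: 10 7,4'-bis(O-TBS) angular pyranoisoflavone (8,8-dimethylpyran fused at C2'–O/C3')
Conditions: PhNEt2, 200 °C, sealed tube, N2, 3 h
Reagents that add atoms: none
Why: Aromatic propargyl Claisen. The [3,3] shift breaks the B-ring aromaticity to give an allenyl-cyclohexadienone, which tautomerises to the aryl allene, undergoes a [1,5]-H shift and closes by 6π-oxa-electrocyclisation to the 2,2-dimethyl-2H-chromene. Because C1' is substituted, the new C–C bond can only form at C3', which fixes the angular regiochemistry; the product is achiral.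

**Step 6**
Reactant: 10 bis-TBS pyranoisoflavone
Product: 11 Sophoraisoflavone A
Conditions: TBAF/AcOH (1:1), THF, 0 °C → rt, 2 h
Reagents that add atoms: none
Why: Buffered fluoride desilylation of the two aryl silyl ethers. Buffering spares the acid-sensitive chromene and the base-sensitive isoflavone C2=C3; no stereocentre is involved.

## Compound list
1 | phloroglucinol | Oc1cc(O)cc(O)c1 | starting material
2 | 2,4-dihydroxyphenylacetic acid | OC(=O)Cc1ccc(O)cc1O | starting material
3 | 2-(2,4-dihydroxyphenyl)-1-(2,4,6-trihydroxyphenyl)ethanone | O=C(Cc1ccc(O)cc1O)c1c(O)cc(O)cc1O | intermediate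
4 | N,N-dimethylformamide | CN(C)C=O | reagent (adds C2)
5 | 2'-hydroxygenistein | O=c1c(-c2ccc(O)cc2O)coc2cc(O)cc(O)c12 | intermediate
6 | tert-butyldimethylsilyl chloride | CC(C)(C)[Si](C)(C)Cl | reagent
7 | 7,4'-bis(TBS)-2'-hydroxygenistein | CC(C)(C)[Si](C)(C)Oc1ccc(-c2coc3cc(O[Si](C)(C)C(C)(C)C)cc(O)c3c2=O)c(O)c1 | intermediate
8 | 3-chloro-3-methylbut-1-yne | CC(C)(Cl)C#C | reagent
9 | 2'-O-(1,1-dimethylpropargyl) bis-TBS isoflavone | C#CC(C)(C)Oc1cc(O[Si](C)(C)C(C)(C)C)ccc1-c1coc2cc(O[Si](C)(C)C(C)(C)C)cc(O)c2c1=O | intermediate
10 | bis-TBS angular pyranoisoflavone | CC1(C)C=Cc2c(O[Si](C)(C)C(C)(C)C)ccc(-c3coc4cc(O[Si](C)(C)C(C)(C)C)cc(O)c4c3=O)c2O1 | intermediate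
11 | Sophoraisoflavone A | CC1(C)C=Cc2c(O)ccc(-c3coc4cc(O)cc(O)c4c3=O)c2O1 | target (achiral, no stereocentres)

**Total steps:** 6. **Longest linear sequence:** 6 (from 1 or 2).

## Three steps most likely to fail
1. **Step 3, regioselective bis-silylation.** It may over-silylate to the tris-TBS compound or protect the 2'-OH instead of the 4'-OH. Fallback: a convergent approach. Suzuki coupling of 5,7-bis(MOM)-3-iodochromone (from phloroacetophenone, DMF-DMA, then I2) with a 2-propargyloxy-4-benzyloxyphenylboronate made from 4-bromoresorcinol. Then run the Claisen and deprotect.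
2. **Step 2, Vilsmeier closure.** The electron-rich resorcinol B-ring may be formylated, or 3 may lactonise. Fallback: a chalcone route. Claisen–Schmidt condensation of 2,4,6-trihydroxyacetophenone with 2,4-bis(benzyloxy)benzaldehyde, then Tl(III) oxidative 2,3-aryl migration to the isoflavone, then debenzylation to 5.
3. **Step 5, Claisen cascade at the crowded C3' (flanked by 2'-O and 4'-OTBS).** It may stall at the allenyl stage or decompose at 200 °C. Fallback: a stepwise pyran build. Install a 3'-prenyl group on the free phenol, then close the chromene by DDQ dehydrogenative cyclisation. Alternatively, condense prenal with the phenol under PhB(OH)2 ortho-direction (Knoevenagel/oxa-6π).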